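The ketone carbon and the carbinol oxygen stand 1,4 to each other across C1'–C6' of the cyclohexene (ring C), so both can be held in a temporary γ-lactone. Once the ring alkene is shifted from C1'=C2' to C2'=C3', ring C is a Diels–Alder retron. The key step is the intramolecular Diels–Alder reaction of (S,Z)-pent-3-en-2-yl (E)-penta-2,4-dienoate. One operation forms C4'–C5' and C1'–C6', closes ring C and the lactone, and relays the single carbinol centre to C5' and C6'. Alkene conjugation, reduction to the lactol, addition of an 8-magnesiated coumarin, selective oxidation and a closing aromatic Claisen rearrangement from O7 to C6 complete the target.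

Key step: step 4

Locants: coumarin atoms carry plain numbers. Ring C atoms are primed: C1' is the acyl-bearing alkene carbon, C2' the =CH, C3' and C4' the two CH2, C5' the CH(CH3), and C6' the CH that bears the 1-hydroxyethyl group. The bicyclic lactones use isobenzofuranone numbers (C3 = carbinol carbon, C3a = C6', C4 = C5', C5 = C4', C7a = C1').

Remark: C7a of 7 is drawn for the endo (cis-fused) mode. Either C7a epimer gives 8, so this centre has no bearing on the route.

Step 1
Reactants: 1 (S)-but-3-yn-2-ol
Product: 3 (S)-pent-3-yn-2-ol, via dilithium salt 2 (not isolated)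
Conditions: n-BuLi (2.1 equiv), THF, −78 to −20 °C; MeI (1.05 equiv), −78 °C to rt; H2O
Reagents that add atoms: iodomethane, CI
Why: Acetylide alkylation of the dilithiated propargylic alcohol is much faster at the alkynide carbon than at the lithium alkoxide in THF, and the carbinol centre is not touched.

Step 2
Reactants: 3 (S)-pent-3-yn-2-ol
Product: 4 (S,Z)-pent-3-en-2-ol
Conditions: H2 (1 atm), Pd/CaCO3 poisoned with Pb(OAc)2, quinoline, Et2O, 0 °C
Reagents that add atoms: none
Why: Lindlar semihydrogenation adds H2 syn on the poisoned palladium surface and stops at the Z alkene, whose geometry later encodes the cis relation of C5' and C6'.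

Step 3
Reactants: 4 (S,Z)-pent-3-en-2-ol; 5 (E)-penta-2,4-dienoic acid
Product: 6 (S,Z)-pent-3-en-2-yl (E)-penta-2,4-dienoate
Conditions: DCC, DMAP (cat.), CH2Cl2, 0 °C to rt
Reagents that add atoms: none
Why: Steglich esterification activates the acid and not the alcohol, so the carbinol C–O bond keeps its S configuration and both alkene geometries survive at this temperature.

Step 4
Reactants: 6 (S,Z)-pent-3-en-2-yl (E)-penta-2,4-dienoate
Product: 7 (3S,3aR,4R,7aS)-3,4-dimethyl-3a,4,5,7a-tetrahydroisobenzofuran-1(3H)-one
Conditions: BHT (cat.), 1,2-dichlorobenzene (0.01 M), 185 °C, sealed vessel, Ar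
Reagents that add atoms: none
Why: This is a concerted, suprafacial thermal [4+2] cycloaddition, a type 1 intramolecular Diels–Alder reaction of an ester-tethered 1,3,8-nonatriene, whose closest known relatives are the cyclisations of allylic and propargylic penta-2,4-dienoates to hydroisobenzofuranones. The terminal diene CH2 (future C4') bonds to the methyl-bearing alkene carbon (C5') and the acyl-bearing diene carbon (C1') bonds to C6', so six-membered ring C closes as the cycloaddition ring and the five-membered lactone closes as the fused ring spanned by the three-atom tether C(=O)–O–CH, which permits only this fused regiochemistry. The Z geometry of the dienophile is carried suprafacially into the cis relation of the C4 methyl group and the C3a–C3 bond (C5' and C6'). The alkene face is chosen by the S carbinol centre: allylic 1,3-strain against the cis methyl group keeps the carbinol hydrogen in the alkene plane, which puts the ester oxygen with the diene on one face and the carbinol methyl group on the other and sets 3a-H trans to 3-H (3S,3aR,4R). C7a follows the endo or exo placement of the tether and needs no control because step 5 removes it. The step therefore needs only π-facial selectivity and a rate advantage over dienoate polymerisation, which high dilution, BHT and the rotamer bias of the secondary carbinol carbon should secure.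

Step 5
Reactants: 7 (3S,3aR,4R,7aS)-3,4-dimethyl-3a,4,5,7a-tetrahydroisobenzofuran-1(3H)-one
Product: 8 (3S,3aR,4R)-3,4-dimethyl-3a,4,5,6-tetrahydroisobenzofuran-1(3H)-one
Conditions: DBU (0.3 equiv), CH2Cl2, rt
Reagents that add atoms: none
Why: Base-catalysed alkene isomerisation through the extended lactone dienolate (γ-protonation) gives the more stable conjugated trisubstituted alkene, erases C7a and cannot touch C3, C3a or C4, whose hydrogens are not acidified.

Step 6
Reactants: 8 (3S,3aR,4R)-3,4-dimethyl-3a,4,5,6-tetrahydroisobenzofuran-1(3H)-one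
Product: 9 (3S,3aR,4R)-3,4-dimethyl-1,3,3a,4,5,6-hexahydroisobenzofuran-1-ol (anomers)
Conditions: i-Bu2AlH (1.1 equiv), CH2Cl2, −78 °C; aq. potassium sodium tartrate
Reagents that add atoms: none
Why: Partial 1,2-reduction of a lactone by i-Bu2AlH stops at the stable aluminium hemiacetal at −78 °C and gives the lactol on work-up, and its labile anomeric centre is of no consequence.

Step 7
Reactants: 10 phloroglucinol; 11 ethyl 2-methylacetoacetate
Product: 12 5,7-dihydroxy-3,4-dimethylcoumarin
Conditions: conc. H2SO4, 0 °C to rt; ice water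
Reagents that add atoms: none
Why: In this Pechmann condensation the three free ring positions of phloroglucinol are equivalent, so only one coumarin can form.

Step 8
Reactants: 12 5,7-dihydroxy-3,4-dimethylcoumarin; 13 3-chloro-3-methylbut-1-yne
Product: 14 5-hydroxy-3,4-dimethyl-7-[(2-methylbut-3-yn-2-yl)oxy]coumarin
Conditions: CuCl2·2H2O (1 mol %), DBU (1.1 equiv), MeCN, 0 °C
Reagents that add atoms: none
Why: In this copper-catalysed O-propargylation of a phenol by a tertiary propargylic chloride the 7-OH is the more acidic and open site, while the 5-OH is screened by the peri 4-methyl group, so one equivalent of base and chloride should go to O7.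

Step 9
Reactants: 14 5-hydroxy-3,4-dimethyl-7-[(2-methylbut-3-yn-2-yl)oxy]coumarin
Product: 15 5-methoxy-3,4-dimethyl-7-[(2-methylbut-3-yn-2-yl)oxy]coumarin
Conditions: MeI, K2CO3, DMF, rt
Reagents that add atoms: iodomethane, CI
Why: Williamson ether synthesis on the only remaining phenol uses the smallest electrophile, which reaches the hindered O5, at a temperature at which the propargyl ether is stable.

Step 10
Reactants: 15 5-methoxy-3,4-dimethyl-7-[(2-methylbut-3-yn-2-yl)oxy]coumarin
Product: 16 8-iodo-5-methoxy-3,4-dimethyl-7-[(2-methylbut-3-yn-2-yl)oxy]coumarin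
Conditions: NIS (1.05 equiv), CF3CO2H (10 mol %), MeCN, 0 °C, dark
Reagents that add atoms: N-iodosuccinimide, O=C1CCC(=O)N1I
Why: Electrophilic aromatic iodination should choose C8, which is activated by O7, O5 and O1 and is less crowded than C6 between two alkoxy groups, while the terminal alkyne is far less nucleophilic than the arene.

Step 11
Reactants: 16 8-iodo-5-methoxy-3,4-dimethyl-7-[(2-methylbut-3-yn-2-yl)oxy]coumarin
Product: 17 8-iodo-5-methoxy-3,4-dimethyl-7-[(2-methylbut-3-en-2-yl)oxy]coumarin
Conditions: H2 (1 atm), Pd/CaCO3 poisoned with Pb(OAc)2, quinoline, EtOAc, rt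
Reagents that add atoms: none
Why: Lindlar semihydrogenation of the terminal alkyne stops at the vinyl group, and the poisoned catalyst without base should leave the aryl iodide and the tetrasubstituted coumarin alkene alone.

Step 12
Reactants: 17 8-iodo-5-methoxy-3,4-dimethyl-7-[(2-methylbut-3-en-2-yl)oxy]coumarin; 9 (3S,3aR,4R)-3,4-dimethyl-1,3,3a,4,5,6-hexahydroisobenzofuran-1-ol
Product: 20 8-{hydroxy[(5R,6R)-6-((S)-1-hydroxyethyl)-5-methylcyclohex-1-en-1-yl]methyl}-5-methoxy-3,4-dimethyl-7-[(2-methylbut-3-en-2-yl)oxy]coumarin (carbinol epimers), via arylmagnesium chloride 18 (not isolated), via chloromagnesium alkoxide 19 (not isolated)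
Conditions: 17, i-PrMgCl·LiCl (1.05 equiv), THF, −40 °C; separately 9, i-PrMgCl (1.0 equiv), THF, −78 °C; combine, −40 to 0 °C; pH 7 buffer
Reagents that add atoms: none
Why: Iodine–magnesium exchange at −40 °C outruns attack on the hindered 3,4-dimethylcoumarin lactone, and the arylmagnesium then adds 1,2 to the enal that is in ring–chain equilibrium with the magnesium lactolate (Grignard addition to a lactol), giving a new carbinol centre that is not controlled and is removed in step 13.

Step 13
Reactants: 20 8-{hydroxy[(5R,6R)-6-((S)-1-hydroxyethyl)-5-methylcyclohex-1-en-1-yl]methyl}-5-methoxy-3,4-dimethyl-7-[(2-methylbut-3-en-2-yl)oxy]coumarin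
Product: 21 8-{(5R,6R)-6-[(S)-1-hydroxyethyl]-5-methylcyclohex-1-ene-1-carbonyl}-5-methoxy-3,4-dimethyl-7-[(2-methylbut-3-en-2-yl)oxy]coumarin
Conditions: activated MnO2 (excess), CH2Cl2, rt
Reagents that add atoms: none
Why: MnO2 oxidation is selective for the alcohol that is both benzylic and allylic, so the saturated secondary carbinol and its S centre should remain.

Step 14
Reactants: 21 8-{(5R,6R)-6-[(S)-1-hydroxyethyl]-5-methylcyclohex-1-ene-1-carbonyl}-5-methoxy-3,4-dimethyl-7-[(2-methylbut-3-en-2-yl)oxy]coumarin
Product: 23 7-hydroxy-8-{(5R,6R)-6-[(S)-1-hydroxyethyl]-5-methylcyclohex-1-ene-1-carbonyl}-5-methoxy-3,4-dimethyl-6-(3-methylbut-2-en-1-yl)coumarin (target), via cyclohexadienone 22 (not isolated)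
Conditions: BHT (cat.), m-xylene, 130 °C, Ar
Reagents that add atoms: none
Why: In this aromatic Claisen rearrangement ([3,3]) of the 1,1-dimethylallyl aryl ether C8 is blocked by the acyl group, so the allyl terminus goes to C6 and appears there as a prenyl group, and tautomerisation of the dienone frees the chelated 7-OH under neutral conditions that spare the enone and all three stereocentres.

Compound list
1 | (S)-but-3-yn-2-ol | C#C[C@H](C)O | starting material
2 | dilithium salt of (S)-but-3-yn-2-ol (C-lithio alkynide, O-lithium alkoxide) | [Li]C#C[C@H](C)O[Li] | intermediate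
3 | (S)-pent-3-yn-2-ol | CC#C[C@H](C)O | intermediate
4 | (S,Z)-pent-3-en-2-ol | C/C=C\[C@H](C)O | intermediate
5 | (E)-penta-2,4-dienoic acid | C=C/C=C/C(=O)O | starting material
6 | (S,Z)-pent-3-en-2-yl (E)-penta-2,4-dienoate | C/C=C\[C@H](C)OC(=O)/C=C/C=C | intermediate
7 | (3S,3aR,4R,7aS)-3,4-dimethyl-3a,4,5,7a-tetrahydroisobenzofuran-1(3H)-one | O=C1[C@H]2C=CC[C@@H](C)[C@H]2[C@H](C)O1 | intermediate
8 | (3S,3aR,4R)-3,4-dimethyl-3a,4,5,6-tetrahydroisobenzofuran-1(3H)-one | O=C1C2=CCC[C@@H](C)[C@H]2[C@H](C)O1 | intermediate
9 | (3S,3aR,4R)-3,4-dimethyl-1,3,3a,4,5,6-hexahydroisobenzofuran-1-ol (anomers) | OC1C2=CCC[C@@H](C)[C@H]2[C@H](C)O1 | intermediate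
10 | phloroglucinol | Oc1cc(O)cc(O)c1 | starting material
11 | ethyl 2-methylacetoacetate | CCOC(=O)C(C)C(C)=O | starting material
12 | 5,7-dihydroxy-3,4-dimethylcoumarin | Cc1c(C)c2c(O)cc(O)cc2oc1=O | intermediate
13 | 3-chloro-3-methylbut-1-yne | C#CC(C)(C)Cl | starting material
14 | 5-hydroxy-3,4-dimethyl-7-[(2-methylbut-3-yn-2-yl)oxy]coumarin | Cc1c(C)c2c(O)cc(OC(C)(C)C#C)cc2oc1=O | intermediate
15 | 5-methoxy-3,4-dimethyl-7-[(2-methylbut-3-yn-2-yl)oxy]coumarin | COc1cc(OC(C)(C)C#C)cc2oc(=O)c(C)c(C)c12 | intermediate
16 | 8-iodo-5-methoxy-3,4-dimethyl-7-[(2-methylbut-3-yn-2-yl)oxy]coumarin | COc1cc(OC(C)(C)C#C)c(I)c2oc(=O)c(C)c(C)c12 | intermediate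
17 | 8-iodo-5-methoxy-3,4-dimethyl-7-[(2-methylbut-3-en-2-yl)oxy]coumarin | COc1cc(OC(C)(C)C=C)c(I)c2oc(=O)c(C)c(C)c12 | intermediate
18 | {5-methoxy-3,4-dimethyl-7-[(2-methylbut-3-en-2-yl)oxy]-2-oxo-2H-chromen-8-yl}magnesium chloride | COc1cc(OC(C)(C)C=C)c([Mg]Cl)c2oc(=O)c(C)c(C)c12 | intermediate
19 | chloromagnesium alkoxide of (5R,6R)-6-[(S)-1-hydroxyethyl]-5-methylcyclohex-1-ene-1-carbaldehyde | O=CC1=CCC[C@@H](C)[C@H]1[C@H](C)O[Mg]Cl | intermediate
20 | 8-{hydroxy[(5R,6R)-6-((S)-1-hydroxyethyl)-5-methylcyclohex-1-en-1-yl]methyl}-5-methoxy-3,4-dimethyl-7-[(2-methylbut-3-en-2-yl)oxy]coumarin (carbinol epimers) | COc1cc(OC(C)(C)C=C)c(C(O)C2=CCC[C@@H](C)[C@H]2[C@H](C)O)c2oc(=O)c(C)c(C)c12 | intermediate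
21 | 8-{(5R,6R)-6-[(S)-1-hydroxyethyl]-5-methylcyclohex-1-ene-1-carbonyl}-5-methoxy-3,4-dimethyl-7-[(2-methylbut-3-en-2-yl)oxy]coumarin | COc1cc(OC(C)(C)C=C)c(C(=O)C2=CCC[C@@H](C)[C@H]2[C@H](C)O)c2oc(=O)c(C)c(C)c12 | intermediate
22 | 6-prenyl-6H-cyclohexa-dienone tautomer of the target (C7 ketone, C6 sp3) | COC1=C2C(C)=C(C)C(=O)OC2=C(C(=O)C3=CCC[C@@H](C)[C@H]3[C@H](C)O)C(=O)C1CC=C(C)C | intermediate
23 | 7-hydroxy-8-{(5R,6R)-6-[(S)-1-hydroxyethyl]-5-methylcyclohex-1-ene-1-carbonyl}-5-methoxy-3,4-dimethyl-6-(3-methylbut-2-en-1-yl)coumarin | COc1c(CC=C(C)C)c(O)c(C(=O)C2=CCC[C@@H](C)[C@H]2[C@H](C)O)c2oc(=O)c(C)c(C)c12 | target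

Total step count: 14. Longest linear sequence: 9 (steps 1–6 and 12–14).

Steps most likely to fail

Step 4. The cycloaddition of the unactivated Z alkene may be too slow, because the ester tether prefers its unreactive rotamer, and thermal polymerisation of the dienoate may then win. The fallback replaces the neutral cycloaddition by an inverse-electron-demand pyrone cycloaddition. Setting out from 4, Steglich esterification with commercial 2-oxo-2H-pyran-3-carboxylic acid (O=C(O)c1cccoc1=O) would give the pyrone ester F1. On heating in toluene (110–140 °C) the electron-poor 2-pyrone should add the tethered alkene across its C3 and C6 to the bridged bicyclic lactone F2. This adduct loses CO2 in the same flask and leaves the dienyl lactone F3, with the same two ring bonds and the same allylic-strain control of the face. Hydrogenation of the distal disubstituted alkene with RhCl(PPh3)3 and H2 in benzene comes back to the route at 8 and makes step 5 unnecessary.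

Step 12. The arylmagnesium may attack the coumarin lactone of a second molecule or be quenched by proton transfer from the acidic 4-methyl group. The lactolate may also open too slowly at the low temperature that the reagent tolerates. The fallback is a Nozaki–Hiyama–Kishi coupling run in Barbier mode. Setting out from 17 and 9, divalent chromium (CrCl2, excess) with NiCl2 (cat.) in DMF at rt would turn the iodide into the non-basic trivalent arylchromium dichloride F4. This species ignores lactones and free hydroxyl groups and adds only to the open hydroxy enal F5, the ring–chain tautomer of 9. The sequence comes back to the route at 20.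

Step 13. Oxidation at a carbinol crowded by two ortho substituents may be sluggish. This electron-rich carbinol may also ionise under traces of acid, with capture of the cation by the side-chain hydroxyl. The fallback differentiates the two alcohols by protection instead of by the oxidant. Setting out from 20, Et3SiCl and imidazole in CH2Cl2 at −20 °C should silylate the less hindered side-chain alcohol and give the mono(triethylsilyl) ether F6. Dess–Martin oxidation buffered with NaHCO3 would give the silyl-protected ketone F7. HF·pyridine in THF with added pyridine at 0 °C removes the silyl group and comes back to the route at 21.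

Further compounds
F1 | step 4 | (S,Z)-pent-3-en-2-yl 2-oxo-2H-pyran-3-carboxylate | C/C=C\[C@H](C)OC(=O)c1cccoc1=O
F2 | step 4 | bridged 2-oxabicyclo[2.2.2]oct-5-en-3-one adduct fused to the γ-lactone (orientation of the CO2 bridge immaterial) | O=C1C23C=CC(OC2=O)[C@@H](C)[C@H]3[C@H](C)O1
F3 | step 4 | (3S,3aR,4R)-3,4-dimethyl-3a,4-dihydroisobenzofuran-1(3H)-one | O=C1C2=CC=C[C@@H](C)[C@H]2[C@H](C)O1
F4 | step 12 | {5-methoxy-3,4-dimethyl-7-[(2-methylbut-3-en-2-yl)oxy]-2-oxo-2H-chromen-8-yl}chromium dichloride | COc1cc(OC(C)(C)C=C)c([Cr](Cl)Cl)c2oc(=O)c(C)c(C)c12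
F5 | step 12 | (5R,6R)-6-[(S)-1-hydroxyethyl]-5-methylcyclohex-1-ene-1-carbaldehyde | O=CC1=CCC[C@@H](C)[C@H]1[C@H](C)O
F6 | step 13 | side-chain mono(triethylsilyl) ether of 20 (carbinol epimers) | COc1cc(OC(C)(C)C=C)c(C(O)C2=CCC[C@@H](C)[C@H]2[C@H](C)O[Si](CC)(CC)CC)c2oc(=O)c(C)c(C)c12
F7 | step 13 | side-chain triethylsilyl ether of 21 | COc1cc(OC(C)(C)C=C)c(C(=O)C2=CCC[C@@H](C)[C@H]2[C@H](C)O[Si](CC)(CC)CC)c2oc(=O)c(C)c(C)c12
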